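**Plan**

1. Numbering (halimane type): ring A = C1–C5 and C10 (C4 carries Me and CO2Me, olefin C1=C10); ring B = C5–C10 (Me on C8; Me and the side chain C11–C15 on C9, Me on C13).
2. Cuts: the propanoate and the side chain at C12–C13; ring A at C4–C5/C2–C3 plus the C4 methyl; C10–C1; C9–C11; last, ring B at C5–C6 and C8–C9.
3. Enabling feature: C10 is the only sp2 ring-fusion atom and lies between quaternary C9 and C5. Ring B is therefore a masked cyclohex-2-enone with C10 as carbonyl: C5–C10–C9 is a methyl ketone (activated by a tert-butyl ester that leaves as CO2 in the same flask) and C6–C7–C8 with its methyl is crotonaldehyde.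
4. Forward: ring B by an organocatalytic Michael/aldol-condensation/decarboxylation cascade; C9 made quaternary by α′-vinylation; 1,4-reduction/enol triflation and Stille vinylation turn the C10 carbonyl into a 1-vinylcyclohexene; Diels–Alder with methyl acrylate closes ring A with C1=C10 in place; C4 methylation; B-alkyl Suzuki coupling joins the (E)-C4 alcohol unit; propanoylation.
5. Stereochemistry: C8 from the amine catalyst; C9 by alkylation anti to the C8 methyl; C5 by cycloaddition anti to the axial C9 methyl; C4 by enolate methylation anti to the C5–C6 bond (both C4 epimers converge); E olefin from an E-enol triflate.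

Key step: step 1

Step 1
Reactants: 1 tert-butyl 2-methyl-3-oxobutanoate; 2 (2E)-but-2-enal
Product: 5 (5R,6S)-5,6-dimethylcyclohex-2-en-1-one (formed together with its C6 epimer), via aldehyde keto ester 3 (not isolated), via cyclohexenone tert-butyl ester 4 (not isolated)
Conditions: (S)-2-[diphenyl(trimethylsilyloxy)methyl]pyrrolidine (10 mol%), PhCO2H (10 mol%), toluene, 0 °C → rt; then TsOH·H2O (0.3 equiv), 80 °C
Reagents that add atoms: none
Why: The amine condenses with 2 to an E-iminium ion whose one face is blocked by the diphenyl(silyloxy)methyl group, so the enol of 1 should add through its fully substituted α-carbon (future C9) to the β-carbon (future C8) from the open face (Michael addition, 8R), after which TsOH drives the aldol addition of the acetyl methyl (future C5) to the aldehyde carbon (future C6), dehydration, loss of isobutene and decarboxylation. The closest known reaction type is the diarylprolinol-silyl-ether-catalysed Michael/aldol-condensation route from β-keto esters and enals to 5-substituted cyclohex-2-enones, an organocatalytic Robinson-type [3+3] annulation. Ring B closes by a 6-(enolendo)-exo-trig aldol addition followed by E1cB loss of water, which can start only from the methyl side because the other α-carbon is quaternary at that stage. C8 is under catalyst control, whereas C9 is formed as a mixture in 3 and 4, becomes an epimerisable α-centre in 5 (mainly trans) and is flattened again in step 2, so all its isomers are funnelled forward. The step needs 1,4- over 1,2-addition and a single cyclisation mode: iminium activation makes the β-carbon the only site open to the soft enol, and the quaternary donor carbon leaves one enolisable position for ring closure.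

Step 2
Reactants: 5 (5R,6S)-5,6-dimethylcyclohex-2-en-1-one (C6 epimer mixture); 6 (ethenylsulfinyl)benzene
Product: 8 (5R,6S)-5,6-dimethyl-6-[2-(phenylsulfinyl)ethyl]cyclohex-2-en-1-one (sulfur epimers), via lithium dienolate 7 (not isolated)
Conditions: LiN(i-Pr)2, THF, −78 °C; then 6, −78 → 0 °C; H2O
Reagents that add atoms: none
Why: LiN(i-Pr)2 removes the only α′-hydrogen to give the cross-conjugated dienolate (both C6 epimers of 5 converge), and Michael addition to the vinyl sulfoxide (a vinyl cation equivalent) should occur anti to the neighbouring methyl, which sits pseudoaxial to avoid A1,2 strain, so the new arm ends trans to it (6S), as in kinetic α′-alkylations of 5-substituted 6-methylcyclohexenones.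

Step 3
Reactants: 8 (5R,6S)-5,6-dimethyl-6-[2-(phenylsulfinyl)ethyl]cyclohex-2-en-1-one
Product: 9 (5R,6S)-6-ethenyl-5,6-dimethylcyclohex-2-en-1-one
Conditions: NaHCO3, toluene, 110 °C
Reagents that add atoms: none
Why: Thermal syn-elimination of the alkyl phenyl sulfoxide (sulfoxide pyrolysis) can take a β-hydrogen only from the CH2 next to the quaternary carbon, so the vinyl group forms without touching a stereocentre.

Step 4
Reactants: 9 (5R,6S)-6-ethenyl-5,6-dimethylcyclohex-2-en-1-one
Product: 11 (5R,6S)-6-ethenyl-5,6-dimethylcyclohex-1-en-1-yl trifluoromethanesulfonate, via lithium enolate 10 (not isolated)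
Conditions: LiBH(s-Bu)3, THF, −78 °C; then PhNTf2, −78 → 0 °C
Reagents that add atoms: N-phenylbis(trifluoromethanesulfonimide), O=S(=O)(N(c1ccccc1)S(=O)(=O)C(F)(F)F)C(F)(F)F
Why: The bulky borohydride delivers hydride to the unsubstituted β-carbon of the enone (1,4-reduction, favoured by the α′-quaternary, hindered carbonyl) and the regiodefined enolate is O-sulfonylated (enolate trapping), so the triflate double bond can lie only on the side away from the quaternary carbon.

Step 5
Reactants: 11 (5R,6S)-6-ethenyl-5,6-dimethylcyclohex-1-en-1-yl trifluoromethanesulfonate; 12 tributyl(ethenyl)stannane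
Product: 13 (5R,6S)-1,6-diethenyl-5,6-dimethylcyclohex-1-ene
Conditions: Pd(PPh3)4 (5 mol%), LiCl, THF, 65 °C
Reagents that add atoms: none
Why: Stille cross-coupling of an alkenyl triflate with a vinylstannane (chloride assists transmetalation) should give the 1-vinylcyclohexene with the ring double bond unmoved.

Step 6
Reactants: 13 (5R,6S)-1,6-diethenyl-5,6-dimethylcyclohex-1-ene; 14 methyl prop-2-enoate
Product: 15 methyl (1S,5S,6R,8aS)-5-ethenyl-5,6-dimethyl-1,2,3,5,6,7,8,8a-octahydronaphthalene-1-carboxylate (endo adduct; its C1 epimer is equally usable)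
Conditions: Et2AlCl (0.3 equiv), CH2Cl2, −78 → −20 °C
Reagents that add atoms: none
Why: Lewis-acid-catalysed Diels–Alder reaction of the semicyclic diene in which the ester-bearing carbon should bond to the ring terminus (ortho rule for a 1-substituted diene) and the dienophile should approach anti to the axial C9 methyl of the half-chair that keeps the C8 methyl equatorial, which sets C5 with its hydrogen cis to that methyl and leaves the new olefin at C1=C10.

Step 7
Reactants: 15 methyl (1S,5S,6R,8aS)-5-ethenyl-5,6-dimethyl-1,2,3,5,6,7,8,8a-octahydronaphthalene-1-carboxylate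
Product: 17 methyl (1S,5S,6R,8aR)-5-ethenyl-1,5,6-trimethyl-1,2,3,5,6,7,8,8a-octahydronaphthalene-1-carboxylate, via lithium ester enolate 16 (not isolated)
Conditions: LiN(i-Pr)2, THF, −78 °C; then MeI, DMPU, −78 → 0 °C
Reagents that add atoms: iodomethane, CI
Why: Ester enolate alkylation in which the exocyclic enolate should be methylated on the face anti to the C5–C6 bond (equatorial attack, the usual A1,3-controlled outcome for 2-substituted cyclohexanecarboxylate enolates), so both C4 epimers converge on the isomer with methyl trans and CO2Me cis to that bond.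

Step 8
Reactants: 18 ethyl 3-oxobutanoate
Product: 19 ethyl (2E)-3-{[(trifluoromethyl)sulfonyl]oxy}but-2-enoate
Conditions: aq Me4NOH, Tf2O, toluene, 5 °C
Reagents that add atoms: trifluoromethanesulfonic anhydride, O=S(=O)(OS(=O)(=O)C(F)(F)F)C(F)(F)F
Why: Schotten–Baumann-type enol triflation of a β-keto ester in which the non-chelating ammonium counter-ion lets the enolate react in its extended form, which should give the E-enol triflate (OTf trans to the ester).

Step 9
Reactants: 19 ethyl (2E)-3-{[(trifluoromethyl)sulfonyl]oxy}but-2-enoate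
Product: 20 (2E)-4-hydroxybut-2-en-2-yl trifluoromethanesulfonate
Conditions: (i-Bu)2AlH, CH2Cl2, −78 °C; aq potassium sodium tartrate
Reagents that add atoms: none
Why: Hydride reduction of the conjugated ester to the allylic alcohol at low temperature leaves the alkenyl triflate and the olefin geometry untouched.

Step 10
Reactants: 17 methyl (1S,5S,6R,8aR)-5-ethenyl-1,5,6-trimethyl-1,2,3,5,6,7,8,8a-octahydronaphthalene-1-carboxylate; 20 (2E)-4-hydroxybut-2-en-2-yl trifluoromethanesulfonate
Product: 22 methyl (1S,5S,6R,8aR)-5-[(3E)-5-hydroxy-3-methylpent-3-en-1-yl]-1,5,6-trimethyl-1,2,3,5,6,7,8,8a-octahydronaphthalene-1-carboxylate, via alkylborane 21 (not isolated)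
Conditions: 9-BBN-H, THF, 0 °C → rt; then 20, PdCl2(dppf) (5 mol%), K3PO4, H2O, DMF, 50 °C
Reagents that add atoms: none
Why: The borane should hydroborate only the monosubstituted vinyl group (anti-Markovnikov; the trisubstituted ring olefin is inert), and the B-alkyl Suzuki–Miyaura coupling with the alkenyl triflate proceeds with retention at the sp2 carbon, which delivers the E-trisubstituted side-chain olefin.

Step 11
Reactants: 22 methyl (1S,5S,6R,8aR)-5-[(3E)-5-hydroxy-3-methylpent-3-en-1-yl]-1,5,6-trimethyl-1,2,3,5,6,7,8,8a-octahydronaphthalene-1-carboxylate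
Product: 23 methyl (1S,5S,6R,8aR)-1,5,6-trimethyl-5-[(3E)-3-methyl-5-(propanoyloxy)pent-3-en-1-yl]-1,2,3,5,6,7,8,8a-octahydronaphthalene-1-carboxylate
Conditions: (EtCO)2O, Et3N, DMAP (cat.), CH2Cl2, 0 °C → rt
Reagents that add atoms: propanoic anhydride, CCC(=O)OC(=O)CC
Why: DMAP-catalysed acylation of the primary allylic alcohol should give the propanoate while the hindered tertiary methyl ester stays intact.

**Compound list**

1 | tert-butyl 2-methyl-3-oxobutanoate (racemic) | CC(=O)C(C)C(=O)OC(C)(C)C | starting material
2 | (2E)-but-2-enal | C/C=C/C=O | starting material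
3 | tert-butyl (3R)-2-acetyl-2,3-dimethyl-5-oxopentanoate (both C2 epimers) | CC(=O)C(C)(C(=O)OC(C)(C)C)[C@H](C)CC=O | intermediate
4 | tert-butyl (6R)-1,6-dimethyl-2-oxocyclohex-3-ene-1-carboxylate (both C1 epimers) | CC1(C(=O)OC(C)(C)C)C(=O)C=CC[C@H]1C | intermediate
5 | (5R,6S)-5,6-dimethylcyclohex-2-en-1-one (trans; used with its C6 epimer) | C[C@@H]1C(=O)C=CC[C@H]1C | intermediate
6 | (ethenylsulfinyl)benzene (phenyl vinyl sulfoxide, racemic) | C=CS(=O)c1ccccc1 | starting material
7 | lithium (3R)-2,3-dimethylcyclohexa-1,5-dien-1-olate | [Li]OC1=C(C)[C@H](C)CC=C1 | intermediate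
8 | (5R,6S)-5,6-dimethyl-6-[2-(phenylsulfinyl)ethyl]cyclohex-2-en-1-one (sulfur epimers) | O=S(CC[C@]1(C)C(=O)C=CC[C@H]1C)c1ccccc1 | intermediate
9 | (5R,6S)-6-ethenyl-5,6-dimethylcyclohex-2-en-1-one | C=C[C@]1(C)C(=O)C=CC[C@H]1C | intermediate
10 | lithium (5R,6S)-6-ethenyl-5,6-dimethylcyclohex-1-en-1-olate | C=C[C@]1(C)C(O[Li])=CCC[C@H]1C | intermediate
11 | (5R,6S)-6-ethenyl-5,6-dimethylcyclohex-1-en-1-yl trifluoromethanesulfonate | C=C[C@]1(C)C(OS(=O)(=O)C(F)(F)F)=CCC[C@H]1C | intermediate
12 | tributyl(ethenyl)stannane | C=C[Sn](CCCC)(CCCC)CCCC | starting material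
13 | (5R,6S)-1,6-diethenyl-5,6-dimethylcyclohex-1-ene | C=C[C@]1(C)C(C=C)=CCC[C@H]1C | intermediate
14 | methyl prop-2-enoate | C=CC(=O)OC | starting material
15 | methyl (1S,5S,6R,8aS)-5-ethenyl-5,6-dimethyl-1,2,3,5,6,7,8,8a-octahydronaphthalene-1-carboxylate | C=C[C@]1(C)C2=CCC[C@H](C(=O)OC)[C@@H]2CC[C@H]1C | intermediate
16 | lithium [(5S,6R,8aR)-5-ethenyl-5,6-dimethyl-2,3,5,6,7,8-hexahydronaphthalen-1(8aH)-ylidene](methoxy)methanolate | C=C[C@]1(C)C2=CCCC(=C(OC)O[Li])[C@@H]2CC[C@H]1C | intermediate
17 | methyl (1S,5S,6R,8aR)-5-ethenyl-1,5,6-trimethyl-1,2,3,5,6,7,8,8a-octahydronaphthalene-1-carboxylate | C=C[C@]1(C)C2=CCC[C@](C)(C(=O)OC)[C@@H]2CC[C@H]1C | intermediate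
18 | ethyl 3-oxobutanoate | CCOC(=O)CC(C)=O | starting material
19 | ethyl (2E)-3-{[(trifluoromethyl)sulfonyl]oxy}but-2-enoate | CCOC(=O)/C=C(\C)OS(=O)(=O)C(F)(F)F | intermediate
20 | (2E)-4-hydroxybut-2-en-2-yl trifluoromethanesulfonate | OC/C=C(\C)OS(=O)(=O)C(F)(F)F | intermediate
21 | methyl (1S,5S,6R,8aR)-5-[2-(9-borabicyclo[3.3.1]nonan-9-yl)ethyl]-1,5,6-trimethyl-1,2,3,5,6,7,8,8a-octahydronaphthalene-1-carboxylate | C1CC2CCCC(C1)B2CC[C@]3(C)C4=CCC[C@](C)(C(=O)OC)[C@@H]4CC[C@H]3C | intermediate
22 | methyl (1S,5S,6R,8aR)-5-[(3E)-5-hydroxy-3-methylpent-3-en-1-yl]-1,5,6-trimethyl-1,2,3,5,6,7,8,8a-octahydronaphthalene-1-carboxylate | OC/C=C(\C)CC[C@]1(C)C2=CCC[C@](C)(C(=O)OC)[C@@H]2CC[C@H]1C | intermediate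
23 | methyl (1S,5S,6R,8aR)-1,5,6-trimethyl-5-[(3E)-3-methyl-5-(propanoyloxy)pent-3-en-1-yl]-1,2,3,5,6,7,8,8a-octahydronaphthalene-1-carboxylate | CCC(=O)OC/C=C(\C)CC[C@]1(C)C2=CCC[C@](C)(C(=O)OC)[C@@H]2CC[C@H]1C | target

**Step count:** 11 steps in total. Longest linear sequence: 9 steps (steps 1–7, 10, 11); steps 8 and 9 make the coupling partner.

**Steps most likely to fail**

Step 6. The cycloaddition may take the wrong face of the diene if the half-chair with the axial vinyl group competes, and the aluminium Lewis acid may start cationic oligomerisation of the electron-rich triene. The fallback sets out from 13 and comes back at 15. It replaces Lewis-acid activation of an ester by iminium-ion organocatalysis of an enal. Acrolein with (5R)-5-benzyl-2,2,3-trimethylimidazolidin-4-one hydrochloride in MeCN/H2O (catalyst enantiomer matched to the substrate's own facial bias) should give (1S,5S,6R,8aS)-5-ethenyl-5,6-dimethyl-1,2,3,5,6,7,8,8a-octahydronaphthalene-1-carbaldehyde F1. Pinnick oxidation (NaClO2, NaH2PO4, 2-methylbut-2-ene, t-BuOH/H2O) then gives (1S,5S,6R,8aS)-5-ethenyl-5,6-dimethyl-1,2,3,5,6,7,8,8a-octahydronaphthalene-1-carboxylic acid F2, and Me3SiCHN2 in MeOH/toluene returns methyl ester 15, whose C1 epimers again converge in step 7.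

Step 2. Proton transfer from the acidic α-sulfinyl position of the adduct to unreacted dienolate, and retro-Michael loss, can stall the conjugate addition at the hindered, fully substituted enolate carbon. The fallback sets out from 5 and comes back at 9; it makes no compound outside the list (F0). It forms the C–vinyl bond by cross-coupling instead of conjugate addition: palladium-catalysed α-alkenylation of the ketone enolate with LiN(SiMe3)2, vinyl bromide and Pd2(dba)3/P(t-Bu)3 in THF. Reductive elimination should again occur on the face anti to the C5 methyl, and 8 and step 3 are left out.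

Step 1. The fully substituted enol carbon of 1 may add too slowly to the β-methyl iminium ion, so that the uncatalysed Michael pathway and self-condensation of 2 erode the enantiomeric purity at C8. The fallback sets out from 1 and 2 and comes back at 5; it makes no compound outside the list (F0). It activates the donor instead of the acceptor: a 6′-hydroxy cinchona alkaloid catalyst (bifunctional base and hydrogen-bond catalysis, pseudo-enantiomer chosen for 8R) for the conjugate addition to 3, then TsOH·H2O in the same flask for ring closure and decarboxylation via 4.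

**Further compounds**

F1 | step 6 | (1S,5S,6R,8aS)-5-ethenyl-5,6-dimethyl-1,2,3,5,6,7,8,8a-octahydronaphthalene-1-carbaldehyde | C=C[C@]1(C)C2=CCC[C@H](C=O)[C@@H]2CC[C@H]1C
F2 | step 6 | (1S,5S,6R,8aS)-5-ethenyl-5,6-dimethyl-1,2,3,5,6,7,8,8a-octahydronaphthalene-1-carboxylic acid | C=C[C@]1(C)C2=CCC[C@H](C(=O)O)[C@@H]2CC[C@H]1C
F0 | step 2 | none | none
F0 | step 1 | none | none
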